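The earlier runs and the new flask were computed with constants of no real substance, noise included.

The ratio of second reagent to starting material is 0.946, so in epsilon and blue, where partner matches starting material, the intermediate the charge can give and the second reagent stand in nearly equal amounts.

in all of them: second reagent 0.0123 M

|  | starting material | partner | remark | time |
|---|---|---|---|---|
| epsilon | 0.013 M | 0.013 M | run made earlier |  |
| zeta | 0.013 M | 0.0065 M | run made earlier |  |
| beta | 0.013 M | 0.026 M | run made earlier |  |
| green | 0.013 M | 0.0130 M | one stirred flow tank at steady state, fed with the mixture as stated, mean residence time 250 h |  |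
| red | 0.013 M (fed, over 20.0 h) | 0.0130 M | all but starting material at the start; starting material goes in evenly over 20.0 h, the run ends at 25 h | 25 h |
| blue | 0.013 M | 0.0130 M | a closed flask charged with all of it at once and left for 25 h | 25 h |
| violet | 0.013 M | 0.0130 M | one stirred flow tank at steady state, fed with the mixture as stated, mean residence time 25 h |  |

| run | time / h | intermediate / % | target / % |
|---|---|---|---|
| epsilon | 2.00 | 60 | 8 |
| epsilon | 4.00 | 45 | 6 |
| epsilon | 8.00 | 29 | 1 |
| epsilon | 12.0 | 24 | 1 |
| epsilon | 25.0 | 11 | 1 |
| zeta | 2.00 | 32 | 3 |
| zeta | 4.00 | 21 | 3 |
| zeta | 8.00 | 5 | 4 |
| zeta | 12.0 | 4 | 3 |
| zeta | 25.0 | 1 | 1 |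
| beta | 2.00 | 65 | 12 |
| beta | 6.00 | 38 | 4 |
| beta | 12.0 | 21 | 0 |
| beta | 20.0 | 13 | 0 |
| beta | 25.0 | 19 | 0 |

(scatter of a reading: 2 percentage points)

- the stated concentrations are those of everything mixed, before any reaction; amounts are the same in each set-up
- the feed brings no volume worth counting
- the earlier runs were made in a closed, stirred flask

* the set-up with the highest amount of intermediate at the outlet or at the end, in percent of the starting material put in ("none" if the first two lie within 2 percentage points) (green / red / blue / violet / none)
* amount of intermediate at the outlet or at the end, in percent of the starting material put in, green
* amount of intermediate at the outlet or at the end, in percent of the starting material put in, red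
* amount of intermediate at the outlet or at the end, in percent of the starting material put in, blue
* amount of intermediate at the outlet or at the end, in percent of the starting material put in, violet

I read the runs this way: partner and starting material give intermediate within the first readings, and the intermediate is then lost one for one with second reagent. With equal amounts, the share y left at time t follows

y = 1 / (1 + t/T)

Here T is the loss time, the time in which intermediate facing an equal amount of second reagent falls to 0.5 of its start. You can get it in two ways.

From epsilon, between 2.00 h and 25.0 h, the law gives T = 3.10 h.

In zeta, second reagent stands above the partner, which invites the pseudo-first-order shortcut: hold c(second reagent) fixed and take the slope of ln y between 2.00 h and 12.0 h. That gives T = 4.55 h, longer than epsilon's.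

The shortcut cheats. It keeps c(second reagent) at 0.0123 M, but if all the partner has become intermediate and the loss is one for one, the reading at 12.0 h puts the reagent at 0.00632 M. If you let it fall one for one with the intermediate, zeta gives T = 2.75 h. Both are readings with their scatter, and I take the mean, 2.92 h.

The small thing is the excess of intermediate over second reagent, e = 5.38% of the charge. It lifts blue from 10.5% on the plain law to

y = e / (1 − (1 − e) exp(−e t/T)) = 13.4%

For a tank with residence time τ, taking all starting material as reacted,

y + (τ/T) y (y − e) = 1

This gives violet 31.2% and green 13.1%, so violet stands above blue. Red I leave unreckoned.

The forecast names violet, with green 11.6%, red 21%, blue 13% and violet 27%, “Violet wins, because at short residence time the loss is second-order.”, and its green and violet lie below mine.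

The flask gives violet: green 11.7%, red 22.1%, blue 13.3%, violet 27.0%.

    target → over-reaction product (k = 3.40 × 10⁻⁴ s⁻¹)
    starting material + partner → intermediate (k = 0.180 L mol⁻¹ s⁻¹)
    second reagent + intermediate → target (k = 0.00740 L mol⁻¹ s⁻¹)

In violet, 6.66% of the starting material leaves the tank unreacted. Call that share a. The balance with the same T then reads

y + (τ/T) y (y + a − e) = 1 − a

and it gives 27.2% of intermediate at the violet outlet.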